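Left-handed product grows as left-handed substrate shrinks, so I ask first where it must end. In the south-west run the two together read 51.0% at 2.00 min, about half of the charge, so that left-handed share is my ceiling. The question is how fast the flask approaches it.

| flask | left-handed substrate | right-handed substrate | gas | catalyst | remark | time |
|---|---|---|---|---|---|---|
| south-west | 2 M | 2 M | 200 mM (held) | 100 mM | run made earlier |  |
| east | 2 M | 2 M | 200 mM (held) | 400 mM | run made earlier |  |
| north-west | 1 M | 1 M | 200 mM (held) | 200 mM | run made earlier |  |
| flask | 2.0 M | 2.0 M | 200 mM (held) | 200 mM |  | 2.0 min |

| run | time / min | left-handed product / % | left-handed substrate / % |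
|---|---|---|---|
| south-west | 0.667 | 11 | 41 |
| south-west | 1.33 | 19 | 33 |
| south-west | 2.00 | 27 | 24 |
| south-west | 2.50 | 27 | 18 |
| east | 0.667 | 11 | 35 |
| east | 1.33 | 31 | 24 |
| east | 2.00 | 38 | 13 |
| east | 2.50 | 42 | 9 |
| north-west | 0.333 | 12 | 41 |
| north-west | 0.833 | 20 | 34 |
| north-west | 1.50 | 36 | 20 |
| north-west | 2.50 | 40 | 5 |

(standard deviation of a reading: 2 percentage points)

- catalyst is single-handed; left-handed substrate and right-handed substrate are mirror images of each other, charged as a racemate, each of them at the stated concentration
- at the start none of the gas is in solution
- partner is what gas becomes in solution

- left-handed product at 2.0 min, in percent of the left-handed substrate and right-handed substrate together charged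
- concentration of partner in solution at 2.0 min, in percent of saturation

First I take the main step alone, with the rate proportional to catalyst. The south-west run keeps 48.0% of its left-handed substrate at 2.00 min. Reckoned with first-order loss of left-handed substrate, doubling the catalyst of the south-west run squares that fraction and gives 38.5% product, and quadrupling it gives 47.3%.

Then I add the entry of gas into solution as partner. The east run, with 400 mM of catalyst, reads 38%, less than that reckoning, so proportion fails. I replace it with the gain per doubling, the points of left-handed product added at this time by each doubling of catalyst, other charges fixed: 5.5 percentage points between the south-west and east runs. The flask lies one doubling above the south-west run, which gives 32.5%, down from 38.5%.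

Right-handed substrate is charged alike in the south-west run, the east run and the flask, so I change nothing for it. My rule gives no figure for partner.

The forecast says 32% and 45% of saturation, judging that “gas transfer into solution is partly limiting”. My own figure for the product is 32.5%.

The flask gives 31.8%, with partner at 48.1% of saturation, and with a doubled transfer coefficient the product stands at 39.9%, more than in the flask. One doubling down from the flask, the gain gives 26.3%, and the south-west charge without scatter stands at 24.9% at the asked time.

    gas ⇌ partner, rate k1*(csat - [partner]) (kL = 0.150 s⁻¹)
    partner + catalyst + left-handed substrate → catalyst + left-handed product (k = 0.570 L² mol⁻² s⁻¹)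
    partner + catalyst + right-handed substrate → catalyst + right-handed product (k = 0.340 L² mol⁻² s⁻¹)

For a neighbour flask, the same in all but its 0.34 M of catalyst, the gain gives 36.0%. The computed result is 36.2%.

(Readings and results are calculated from invented constants, noise included.)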